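## Retrosynthetic overview

1. Feature: in ring B (seven-membered), C8 and C9 carry a cis 8α,9α-oxirane next to the 10α-hydroxyl on C10, and C10 adjoins quaternary C1. A singlet-oxygen ene reaction on a C9=C10 alkene whose only allylic hydrogen is 8α-H leaves this pattern, once the C10 hydroperoxide has passed on one oxygen.
2. Target ⇒ C6 angeloylation of the epoxy triol ⇒ oxidation cascade on 8αH-dauc-9-ene-4β,6α-diol, with the oxirane formed last.
3. Ring B ⇒ ring-closing metathesis at C9=C10. The C1 vinyl group comes from a C10 dimethyl acetal and the C4 carbinol from isopropyl addition to a C4 ketone.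
4. C5–C6 ⇒ anti aldol of a regiodefined cyclopentanone enolate (C1 set by catalytic asymmetric conjugate methylation) with (S)-3-methylpent-4-enal. C8 must be one configuration because its α-hydrogen relays chirality to C10.
5. Ring order: ring A is bought as a cyclopentenone, ring B is closed in step 13, and the oxirane is closed in step 14.

Key step: step 14

Assumption: daucane numbering and α/β descriptors (β = face of the C1 methyl) are used for all intermediates, and in steps 2 and 7 the ligand antipode is taken that gives the configuration drawn.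

## Route

Step 1
Reactants: 1 (E)-but-2-en-1-ol
Product: 2 (E)-but-2-en-1-yl methyl carbonate
Conditions: ClCO2Me, pyridine, CH2Cl2, 0 °C
Reagents that add atoms: methyl chloroformate, COC(=O)Cl
Why: O-Acylation of the primary allylic alcohol with a chloroformate installs the carbonate leaving group, which later also supplies the base (methoxide) for the allylic alkylation; no stereocentre is formed.

Step 2
Reactants: 2 (E)-but-2-en-1-yl methyl carbonate; 3 dimethyl malonate
Product: 4 dimethyl (R)-2-(but-3-en-2-yl)malonate
Conditions: [Ir(cod)Cl]2 (2 mol %), binaphthol-derived N,N-bis(1-phenylethyl)phosphoramidite (4 mol %), 1,5,7-triazabicyclo[4.4.0]dec-5-ene (8 mol %), THF, rt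
Reagents that add atoms: none
Why: In this iridium-catalysed asymmetric allylic alkylation under salt-free conditions the malonate attacks the methyl-bearing terminus of the allyl–iridium intermediate, so the branched product forms and the phosphoramidite ligand sets the future C8; any linear isomer is removed by chromatography.

Step 3
Reactants: 4 dimethyl (R)-2-(but-3-en-2-yl)malonate
Product: 5 methyl (S)-3-methylpent-4-enoate
Conditions: LiCl, H2O, DMSO, 150 °C
Reagents that add atoms: none
Why: Krapcho dealkoxycarbonylation removes one ester by chloride attack on its methyl group and loss of CO2, and the stereocentre, which is β to the remaining ester and not acidic, is untouched.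

Step 4
Reactants: 5 methyl (S)-3-methylpent-4-enoate
Product: 6 (S)-3-methylpent-4-enal
Conditions: iBu2AlH (1.05 equiv), CH2Cl2, −78 °C; aq Rochelle salt
Reagents that add atoms: none
Why: Partial reduction of the ester with iBu2AlH stops at the aluminium hemiacetal at −78 °C, which releases the aldehyde only on work-up; the volatile aldehyde is used as a dried solution.

Step 5
Reactants: 7 3-ethoxycyclopent-2-en-1-one; 8 1,3-dithiane
Product: 11 3-(1,3-dithian-2-yl)cyclopent-2-en-1-one, via 2-lithio-1,3-dithiane 9 (not isolated), via carbinol adduct 10 (not isolated)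
Conditions: 8, n-BuLi, THF, −30 °C; 7, −78 → 0 °C; then 1 M aq HCl, rt
Reagents that add atoms: water, O
Why: The Corey–Seebach lithiodithiane adds 1,2 to the vinylogous ester, and acid then hydrolyses the enol ether and expels the tertiary hydroxyl (Stork–Danheiser transposition), which places the masked C10 formyl group on the enone β-carbon.

Step 6
Reactants: 11 3-(1,3-dithian-2-yl)cyclopent-2-en-1-one
Product: 12 3-(dimethoxymethyl)cyclopent-2-en-1-one
Conditions: PhI(OCOCF3)2 (1.5 equiv), MeOH, 0 °C → rt
Reagents that add atoms: methanol, CO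
Why: Oxidative dithiane cleavage with a hypervalent iodine reagent in methanol traps the thionium ions with solvent and gives the dimethyl acetal directly, so no sulfur is left to poison the copper catalyst and the sensitive free enone aldehyde is never formed.

Step 7
Reactants: 12 3-(dimethoxymethyl)cyclopent-2-en-1-one; 13 trimethylaluminium
Product: 15 (S)-3-(dimethoxymethyl)-3-methylcyclopent-1-en-1-yl acetate, via dimethylaluminium enolate 14 (not isolated)
Conditions: 13 (2 equiv), Cu(OTf)2 (5 mol %), chiral sulfonate-bearing N-aryl imidazolinium salt (1,2-diphenylethylenediamine backbone) pre-treated with Ag2O as carbene source (5 mol %), THF, −78 → −30 °C; then Ac2O, −30 °C → rt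
Reagents that add atoms: acetic anhydride, CC(=O)OC(C)=O
Why: In this copper-catalysed asymmetric conjugate addition of a trialkylaluminium to a β-substituted cyclopentenone, the chiral carbene–copper methyl species adds to one enone face and sets quaternary C1 (S), and O-acetylation of enolate 14 fixes the C4–C5 enolate regiochemistry without the silyl triflates that would ionise the acetal.

Step 8
Reactants: 15 (S)-3-(dimethoxymethyl)-3-methylcyclopent-1-en-1-yl acetate; 6 (S)-3-methylpent-4-enal
Product: 18 (2S,3S)-3-(dimethoxymethyl)-2-[(1S,3S)-1-hydroxy-3-methylpent-4-en-1-yl]-3-methylcyclopentan-1-one, via lithium enolate 16 (not isolated), via chlorozinc enolate 17 (not isolated)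
Conditions: MeLi (2.05 equiv), THF, 0 °C; ZnCl2 (1.1 equiv), −78 °C; 6, −78 → −40 °C; aq NH4Cl
Reagents that add atoms: none
Why: Cleavage of the enol acetate with MeLi regenerates the C4–C5 enolate regiospecifically, and its zinc aldol reaction runs through a Zimmerman–Traxler chair in which the ring-locked E-enolate gives the anti aldol (C6) and the aldehyde reaches C5 on the face opposite the bulky dimethoxymethyl group (C5–C6 bond cis to the C1 methyl); diastereomers that stem from the minor enantiomers of 6 and 15 are removed here by chromatography.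

Step 9
Reactants: 18 aldol adduct
Product: 19 (2S,3S)-3-(dimethoxymethyl)-3-methyl-2-[(1S,3S)-3-methyl-1-(triethylsilyloxy)pent-4-en-1-yl]cyclopentan-1-one
Conditions: Et3SiCl, imidazole, DMAP (cat.), CH2Cl2, 0 °C → rt
Reagents that add atoms: chlorotriethylsilane, CC[Si](Cl)(CC)CC
Why: Standard silylation of the secondary alcohol under mild base blocks retro-aldol cleavage in the next step, and a chlorosilane with imidazole leaves the acetal alone.

Step 10
Reactants: 19 silyl ether ketone; 20 isopropylmagnesium chloride
Product: 21 (1R,2S,3S)-3-(dimethoxymethyl)-3-methyl-2-[(1S,3S)-3-methyl-1-(triethylsilyloxy)pent-4-en-1-yl]-1-(propan-2-yl)cyclopentan-1-ol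
Conditions: LaCl3·2LiCl (1.1 equiv), THF, rt; 20 (1.5 equiv), 0 °C; aq NH4Cl
Reagents that add atoms: none
Why: In this lanthanide-promoted Grignard 1,2-addition the lanthanum salt activates the carbonyl and suppresses enolisation and β-hydride reduction, and the nucleophile comes from the α face, trans to the C5 side chain and away from the pseudo-axial C1 methyl, which puts the 4-hydroxyl β.

Step 11
Reactants: 21 tertiary carbinol
Product: 22 (1S,2S,3R)-3-hydroxy-2-[(1S,3S)-1-hydroxy-3-methylpent-4-en-1-yl]-1-methyl-3-(propan-2-yl)cyclopentane-1-carbaldehyde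
Conditions: 1 M aq HCl, THF, rt
Reagents that add atoms: water, O
Why: Aqueous acid hydrolyses the dimethyl acetal and the triethylsilyl ether in one operation; C1 bears no hydrogen, so the aldehyde cannot epimerise, and C10 lies trans to both hydroxyl-bearing groups, which disfavours lactol formation.

Step 12
Reactants: 22 dihydroxy aldehyde
Product: 23 (1R,2S,3R)-3-ethenyl-2-[(1S,3S)-1-hydroxy-3-methylpent-4-en-1-yl]-3-methyl-1-(propan-2-yl)cyclopentan-1-ol
Conditions: Ph3PCH3Br (5 equiv), KOtBu (4.8 equiv), THF, 0 °C → rt
Reagents that add atoms: methyltriphenylphosphonium bromide, C[P+](c1ccccc1)(c1ccccc1)c1ccccc1.[Br-]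
Why: Wittig methylenation of the non-enolisable neopentyl aldehyde with excess ylide gives the C1 vinyl group, while the two hydroxyls are only deprotonated and return on work-up.

Step 13
Reactants: 23 diene diol
Product: 24 8αH-dauc-9-ene-4β,6α-diol (8β-methyl, 1β-methyl, 5α-H, trans-fused)
Conditions: second-generation Grubbs catalyst (5 mol %), CH2Cl2 (2 mM), reflux
Reagents that add atoms: none
Why: In this ring-closing metathesis the catalyst loads on the less hindered side-chain vinyl group and closes onto the C1 vinyl group, forming the cis C9=C10 alkene of trans-fused ring B with loss of ethene; no stereocentre changes.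

Step 14
Reactants: 24 8αH-dauc-9-ene-4β,6α-diol
Product: 26 8α,9α-epoxydaucane-4β,6α,10α-triol, via 10α-hydroperoxide 25 (not isolated)
Conditions: O2 (bubbled), 5,10,15,20-tetraphenylporphyrin (1 mol %), Ti(OiPr)4 (1.5 equiv), 4 Å molecular sieves, CH2Cl2, 0 °C, visible light (sodium lamp or white LED); then water, filtration through Celite
Reagents that add atoms: oxygen, O=O
Why: Sensitised singlet oxygen adds to C9=C10 in a concerted, suprafacial Schenck ene reaction in which the C10–O bond forms while 8α-H moves to the outer oxygen and the alkene shifts to C8=C9 (hydroperoxide 25); because C1 is quaternary, 8α-H is the only allylic hydrogen, so only this regioisomer and only the α face are productive, and C8 relays its configuration to C10. The reactive conformer should be the twist-boat of ring B, where the 8β-methyl is pseudo-equatorial, 8α-H stands perpendicular to the alkene plane and the C1 methyl screens the β face, whereas in the chair the two methyls are syn-axial and 8α-H lies in the alkene plane, so that form is strained and unreactive. Ti(OiPr)4, present from the start, binds the C10 peroxide and alkoxide and passes the outer peroxide oxygen to C8=C9 inside a Sharpless-type titanium assembly, most likely between two bound substrate molecules because attack along the O–O axis within one molecule is strained, so that 25 isomerises overall to 26. The oxirane is closed by a concerted syn [2+1] oxygen-atom transfer to the alkene rather than by a stepwise exo or endo cyclisation, and C8 and C9 are set by delivery from titanium held on the 10α-oxygen, reinforced by the 6α-alkoxide on the same face, hence the cis epoxy alcohol. The chemoselectivity needed is that the trisubstituted, more electron-rich C8=C9 alkene of 25 must not meet a second singlet oxygen; fast titanium-mediated epoxidation in the same flask removes it, and more than one equivalent of Ti(OiPr)4 is used because the 4,6-diol ties up one. The closest known reaction type is the one-pot photooxygenation of cycloalkenes in the presence of Ti(OiPr)4 to give cis epoxy alcohols.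

Step 15
Reactants: 26 8α,9α-epoxydaucane-4β,6α,10α-triol; 27 angelic acid
Product: 29 target, via mixed anhydride 28 (not isolated)
Conditions: 27 (1.2 equiv), 2,4,6-trichlorobenzoyl chloride, Et3N, toluene, rt, salt filtered off; then 26, toluene, 80 °C, no DMAP
Reagents that add atoms: none
Why: In this Yamaguchi esterification the alcohol attacks the unhindered angeloyl carbonyl of 28; the equatorial secondary 6α-hydroxyl should react ahead of the neopentyl 10α-hydroxyl (flanked by quaternary C1 and the oxirane) and the tertiary 4β-hydroxyl, and leaving out DMAP avoids the addition–elimination that turns angelate into tiglate.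

## Compound list

1 | (E)-but-2-en-1-ol | C/C=C/CO | starting material
2 | (E)-but-2-en-1-yl methyl carbonate | C/C=C/COC(=O)OC | intermediate
3 | dimethyl malonate | COC(=O)CC(=O)OC | starting material
4 | dimethyl (R)-2-(but-3-en-2-yl)malonate | COC(=O)C(C(=O)OC)[C@H](C)C=C | intermediate
5 | methyl (S)-3-methylpent-4-enoate | COC(=O)C[C@H](C)C=C | intermediate
6 | (S)-3-methylpent-4-enal | O=CC[C@H](C)C=C | intermediate
7 | 3-ethoxycyclopent-2-en-1-one | CCOC1=CC(=O)CC1 | starting material
8 | 1,3-dithiane | C1CSCSC1 | starting material
9 | 2-lithio-1,3-dithiane | [Li]C1SCCCS1 | intermediate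
10 | 1-(1,3-dithian-2-yl)-3-ethoxycyclopent-2-en-1-ol (racemic) | CCOC1=CC(O)(C2SCCCS2)CC1 | intermediate
11 | 3-(1,3-dithian-2-yl)cyclopent-2-en-1-one | O=C1C=C(C2SCCCS2)CC1 | intermediate
12 | 3-(dimethoxymethyl)cyclopent-2-en-1-one | COC(OC)C1=CC(=O)CC1 | intermediate
13 | trimethylaluminium | C[Al](C)C | starting material
14 | dimethylaluminium (S)-3-(dimethoxymethyl)-3-methylcyclopent-1-en-1-olate | C[Al](C)OC1=C[C@@](C)(C(OC)OC)CC1 | intermediate
15 | (S)-3-(dimethoxymethyl)-3-methylcyclopent-1-en-1-yl acetate | CC(=O)OC1=C[C@@](C)(C(OC)OC)CC1 | intermediate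
16 | lithium (S)-3-(dimethoxymethyl)-3-methylcyclopent-1-en-1-olate | [Li]OC1=C[C@@](C)(C(OC)OC)CC1 | intermediate
17 | chlorozinc (S)-3-(dimethoxymethyl)-3-methylcyclopent-1-en-1-olate | Cl[Zn]OC1=C[C@@](C)(C(OC)OC)CC1 | intermediate
18 | (2S,3S)-3-(dimethoxymethyl)-2-[(1S,3S)-1-hydroxy-3-methylpent-4-en-1-yl]-3-methylcyclopentan-1-one | O[C@@H](C[C@H](C)C=C)[C@@H]1[C@@](C)(C(OC)OC)CCC1=O | intermediate
19 | (2S,3S)-3-(dimethoxymethyl)-3-methyl-2-[(1S,3S)-3-methyl-1-(triethylsilyloxy)pent-4-en-1-yl]cyclopentan-1-one | CC[Si](CC)(CC)O[C@@H](C[C@H](C)C=C)[C@@H]1[C@@](C)(C(OC)OC)CCC1=O | intermediate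
20 | isopropylmagnesium chloride | CC(C)[Mg]Cl | starting material
21 | (1R,2S,3S)-3-(dimethoxymethyl)-3-methyl-2-[(1S,3S)-3-methyl-1-(triethylsilyloxy)pent-4-en-1-yl]-1-(propan-2-yl)cyclopentan-1-ol | CC[Si](CC)(CC)O[C@@H](C[C@H](C)C=C)[C@@H]1[C@@](C)(C(OC)OC)CC[C@@]1(O)C(C)C | intermediate
22 | (1S,2S,3R)-3-hydroxy-2-[(1S,3S)-1-hydroxy-3-methylpent-4-en-1-yl]-1-methyl-3-(propan-2-yl)cyclopentane-1-carbaldehyde | O[C@@H](C[C@H](C)C=C)[C@@H]1[C@@](C)(C=O)CC[C@@]1(O)C(C)C | intermediate
23 | (1R,2S,3R)-3-ethenyl-2-[(1S,3S)-1-hydroxy-3-methylpent-4-en-1-yl]-3-methyl-1-(propan-2-yl)cyclopentan-1-ol | O[C@@H](C[C@H](C)C=C)[C@@H]1[C@@](C)(C=C)CC[C@@]1(O)C(C)C | intermediate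
24 | 8αH-dauc-9-ene-4β,6α-diol (8β-methyl) | O[C@H]1C[C@H](C)C=C[C@@]2(C)CC[C@@](O)(C(C)C)[C@H]12 | intermediate
25 | 10α-hydroperoxydauc-8-ene-4β,6α-diol | O[C@H]1CC(C)=C[C@@H](OO)[C@@]2(C)CC[C@@](O)(C(C)C)[C@H]12 | intermediate
26 | 8α,9α-epoxydaucane-4β,6α,10α-triol | O[C@H]1C[C@@]2(C)O[C@H]2[C@@H](O)[C@@]2(C)CC[C@@](O)(C(C)C)[C@H]12 | intermediate
27 | angelic acid, (Z)-2-methylbut-2-enoic acid | C/C=C(/C)C(=O)O | starting material
28 | angelic 2,4,6-trichlorobenzoic anhydride | C/C=C(/C)C(=O)OC(=O)c1c(Cl)cc(Cl)cc1Cl | intermediate
29 | 6α-angeloyloxy-8α,9α-epoxydaucane-4β,10α-diol | C/C=C(/C)C(=O)O[C@H]1C[C@@]2(C)O[C@H]2[C@@H](O)[C@@]2(C)CC[C@@](O)(C(C)C)[C@H]12 | target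

Total step count: 15
Longest linear sequence: 12 steps (steps 1–4, then 8–15)

## Steps most likely to fail

**Step 14.** The ene reaction may be slow. The alkene is only 1,2-disubstituted and neopentyl at C10, and only the twist-boat conformer offers 8α-H to the incoming oxygen. Long irradiation then invites a second oxygenation of the C8=C9 alkene and Lewis-acid opening of the new oxirane.

The fallback builds the same array with ground-state reagents. It sets out from 24. Epoxidation with mCPBA (CH2Cl2, NaHCO3, 0 °C) on the face away from both methyls should give 9α,10α-epoxy-8αH-daucane-4β,6α-diol F1. Excess Et2Al(tmp) (diethylaluminium 2,2,6,6-tetramethylpiperidide, toluene, 0 °C) then removes 8α-H, which is cis to the oxirane oxygen, in a syn elimination. This breaks the C9–O bond and gives dauc-8-ene-4β,6α,10α-triol F2. Hydroxyl-directed epoxidation with VO(acac)2 and tBuOOH places the oxirane cis to the 10α-hydroxyl, and the route is rejoined at 26.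

**Step 10.** The secondary Grignard reagent may enolise or reduce the hindered ketone instead of adding to it, or facial selectivity may be poor.

The fallback changes the nucleophile to an sp2 carbon that carries no β-hydrogen and saturates it afterwards. It sets out from 19. Isopropenylmagnesium bromide with LaCl3·2LiCl adds from the same α face and gives the 4-(prop-1-en-2-yl) analogue of 21, F3. Hydrogen-atom-transfer hydrogenation (Mn(dpm)3, PhSiH3, tBuOOH, iPrOH, rt) should engage the 1,1-disubstituted alkene, through its tertiary radical, ahead of the monosubstituted vinyl group. The route is rejoined at 21.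

**Step 7.** Conversion or enantioselectivity may be low, because the β-substituent is branched and Lewis basic next to the reacting carbon.

The fallback gives up catalytic control and uses the enantiopure aldehyde as resolving partner. It sets out from 12.
- Me2CuLi and Me3SiCl (THF, −78 °C) give racemic 3-(dimethoxymethyl)-3-methyl-1-(trimethylsilyloxy)cyclopent-1-ene F4.
- MeLi cleaves it to lithium enolate 16 together with its (R)-enantiomer F5.
- ZnCl2 turns these into 17 and the (R)-chlorozinc enolate F6.
- Aldol reaction with 6 gives 18 beside the diastereomer of opposite configuration at C1, C5 and C6, (2R,3R)-3-(dimethoxymethyl)-2-[(1R,3S)-1-hydroxy-3-methylpent-4-en-1-yl]-3-methylcyclopentan-1-one F7.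
- F7 is separated by chromatography, and the route is rejoined at 18.

## Further compounds

F1 | step 14 | 9α,10α-epoxy-8αH-daucane-4β,6α-diol | O[C@H]1C[C@H](C)[C@H]3O[C@H]3[C@@]2(C)CC[C@@](O)(C(C)C)[C@H]12
F2 | step 14 | dauc-8-ene-4β,6α,10α-triol | O[C@H]1CC(C)=C[C@@H](O)[C@@]2(C)CC[C@@](O)(C(C)C)[C@H]12
F3 | step 10 | 4-(prop-1-en-2-yl) analogue of 21 (same spatial arrangement at all centres) | CC[Si](CC)(CC)O[C@@H](C[C@H](C)C=C)[C@@H]1[C@@](C)(C(OC)OC)CC[C@@]1(O)C(C)=C
F4 | step 7 | racemic 3-(dimethoxymethyl)-3-methyl-1-(trimethylsilyloxy)cyclopent-1-ene | C[Si](C)(C)OC1=CC(C)(C(OC)OC)CC1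
F5 | step 7 | lithium (R)-3-(dimethoxymethyl)-3-methylcyclopent-1-en-1-olate | [Li]OC1=C[C@](C)(C(OC)OC)CC1
F6 | step 7 | chlorozinc (R)-3-(dimethoxymethyl)-3-methylcyclopent-1-en-1-olate | Cl[Zn]OC1=C[C@](C)(C(OC)OC)CC1
F7 | step 7 | (2R,3R)-3-(dimethoxymethyl)-2-[(1R,3S)-1-hydroxy-3-methylpent-4-en-1-yl]-3-methylcyclopentan-1-one | O[C@H](C[C@H](C)C=C)[C@H]1[C@](C)(C(OC)OC)CCC1=O
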